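**Retrosynthetic overview**

- The strategy rests on the single ring, the 14-membered lactone O–C1…C13: C1–C2 is an acetate unit carried by the C13 oxygen, and C3 bears the CH2CO2H arm on the C2=C3 enoate. A C3 carbonyl can therefore serve twice, first as the ring-closing electrophile and then as an (E)-enol triflate.
- The arm is attached last by Negishi coupling of the C3 (E)-enol triflate with BrZnCH2CO2t-Bu. The triflate comes from the β-keto lactone, and that from the β-hydroxy lactone formed in the only ring closure: SmI2 Reformatsky reaction of the C13 bromoacetate with the C3 aldehyde (C2–C3).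
- The open chain is joined at C7–C8 by Zr-catalysed methylalumination of a C8–C24 alkyne and Pd-catalysed allylation with a C3–C7 (E)-allylic chloride made from 3-butyn-1-ol.
- The alkyne takes C9–C14 (C11 and C13 stereocentres) from the statin chlorodiol and C15–C24 from decanal, joined at C14–C15 by dithiane opening of a C13–C14 epoxide. C15 is set by an Evans–Tishchenko reduction, which also leaves only the C13 oxygen acylated.

Key step: step 19

Remark: positions are given in macrolide numbering (C1 = lactone carbonyl, ring oxygen on C13, C24 = chain end); TBS = tert-butyldimethylsilyl, PMB = 4-methoxybenzyl; compound 26 is carried as a mixture of C3 epimers because C3 becomes a ketone in step 20.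

**Route**

Step 1
Reactants: 1 tert-butyl (3R,5S)-6-chloro-3,5-dihydroxyhexanoate
Product: 2 tert-butyl (3R)-3-hydroxy-4-[(2S)-oxiran-2-yl]butanoate
Conditions: K2CO3, MeOH, 0 °C → rt
Reagents that add atoms: none
Why: Chlorohydrin-to-epoxide closure (intramolecular Williamson etherification): the C5 alkoxide should displace the neighbouring primary chloride in a fast 3-exo-tet step, faster than any attack by the C3 hydroxyl, and no bond to a stereocentre is broken while the tert-butyl ester is inert to carbonate in methanol.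

Step 2
Reactants: 2 tert-butyl (3R)-3-hydroxy-4-[(2S)-oxiran-2-yl]butanoate
Product: 3 tert-butyl (3R)-3-(TBSO)-4-[(2S)-oxiran-2-yl]butanoate
Conditions: TBSCl, imidazole, DMF, rt
Reagents that add atoms: tert-butyldimethylsilyl chloride, CC(C)(C)[Si](C)(C)Cl
Why: Imidazole-promoted silylation of a secondary alcohol; it fixes the later C11 oxygen as the silyl ether while the epoxide oxygen is kept for the later C13 hydroxyl.

Step 3
Reactants: 3 tert-butyl (3R)-3-(TBSO)-4-[(2S)-oxiran-2-yl]butanoate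
Product: 4 (3R)-3-(TBSO)-4-[(2S)-oxiran-2-yl]butanal
Conditions: i-Bu2AlH (1.1 equiv), CH2Cl2, −78 °C; aq. potassium sodium tartrate
Reagents that add atoms: none
Why: Partial ester reduction with i-Bu2AlH: the tetrahedral aluminium hemiacetal of the tert-butyl ester should persist at −78 °C and release the aldehyde only on work-up, and the epoxide is not opened at this temperature.

Step 4
Reactants: 4 (3R)-3-(TBSO)-4-[(2S)-oxiran-2-yl]butanal
Product: 5 tert-butyldimethyl{[(2S)-1-[(2S)-oxiran-2-yl]pent-4-yn-2-yl]oxy}silane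
Conditions: dimethyl (1-diazo-2-oxopropyl)phosphonate, K2CO3, MeOH, 0 °C → rt
Reagents that add atoms: dimethyl (1-diazo-2-oxopropyl)phosphonate, COP(=O)(OC)C(=[N+]=[N-])C(C)=O
Why: Ohira–Bestmann (Seyferth–Gilbert) homologation: the diazomethylphosphonate anion adds to the aldehyde and the diazoalkene loses N2 with 1,2-shift to give the terminal alkyne (C8≡C9) under conditions mild enough for the β-silyloxy aldehyde and the epoxide.

Step 5
Reactants: 6 decanal
Product: 7 2-nonyl-1,3-dithiane
Conditions: HS(CH2)3SH, BF3·OEt2, CH2Cl2, 0 °C → rt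
Reagents that add atoms: propane-1,3-dithiol, SCCCS
Why: Lewis-acid-catalysed dithioacetalisation of an unhindered aliphatic aldehyde, which turns C15 into a Corey–Seebach acyl anion equivalent.

Step 6
Reactants: 7 2-nonyl-1,3-dithiane; 5 tert-butyldimethyl{[(2S)-1-[(2S)-oxiran-2-yl]pent-4-yn-2-yl]oxy}silane
Product: 9 (2S,4S)-4-(TBSO)-1-(2-nonyl-1,3-dithian-2-yl)hept-6-yn-2-ol, via 2-lithio-2-nonyl-1,3-dithiane 8 (not isolated)
Conditions: n-BuLi, THF, −25 °C (2.3 equiv of 8 per 5); then 5, −25 → 0 °C; H2O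
Reagents that add atoms: none
Why: Corey–Seebach dithiane alkylation: the lithiated dithiane opens the terminal epoxide at the unsubstituted carbon C14 (SN2), so the C13 configuration is retained; the first equivalent of anion is consumed by the acetylenic C–H, and the resulting lithium acetylide does not open epoxides in THF without a Lewis acid.

Step 7
Reactants: 9 (2S,4S)-4-(TBSO)-1-(2-nonyl-1,3-dithian-2-yl)hept-6-yn-2-ol
Product: 10 (4S,6S)-4-(TBSO)-6-hydroxyheptadec-1-yn-8-one
Conditions: MeI, CaCO3, MeCN/H2O (9:1), 40 °C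
Reagents that add atoms: water, O
Why: Alkylative dithioacetal hydrolysis: S-methylation, ring opening to the thionium ion and addition of water release the C15 ketone under carbonate buffering, which the alkyne, the silyl ether and the β-hydroxy ketone should tolerate.

Step 8
Reactants: 10 (4S,6S)-4-(TBSO)-6-hydroxyheptadec-1-yn-8-one
Product: 11 (4S,6R,8S)-4-(TBSO)-8-hydroxyheptadec-1-yn-6-yl benzoate
Conditions: PhCHO (5 equiv), SmI2 (0.3 equiv), THF, −10 °C
Reagents that add atoms: benzaldehyde, O=Cc1ccccc1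
Why: Evans–Tishchenko reduction: the samarium-bound hemiacetal from the C13 hydroxyl and benzaldehyde delivers hydride intramolecularly to the C15 ketone through a chair-like six-membered transition state, which should set C15 (S) 1,3-anti to C13 and leave C13 as the benzoate and C15 as the free hydroxyl.

Step 9
Reactants: 11 (4S,6R,8S)-4-(TBSO)-8-hydroxyheptadec-1-yn-6-yl benzoate
Product: 12 (4S,6R,8S)-4,8-bis(TBSO)heptadec-1-yn-6-yl benzoate
Conditions: TBSOTf, 2,6-lutidine, CH2Cl2, −78 °C
Reagents that add atoms: tert-butyldimethylsilyl trifluoromethanesulfonate, CC(C)(C)[Si](C)(C)OS(=O)(=O)C(F)(F)F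
Why: Silylation of a hindered secondary alcohol with the silyl triflate and a non-nucleophilic base; the low temperature should suppress benzoate migration.

Step 10
Reactants: 12 (4S,6R,8S)-4,8-bis(TBSO)heptadec-1-yn-6-yl benzoate
Product: 13 (4S,6R,8S)-4,8-bis(TBSO)heptadec-1-yn-6-ol
Conditions: i-Bu2AlH (2.5 equiv), CH2Cl2, −78 °C; aq. potassium sodium tartrate
Reagents that add atoms: none
Why: Reductive ester cleavage with i-Bu2AlH frees the C13 hydroxyl without a free alkoxide in protic base, so 1,3-silyl migration is avoided, and the terminal alkyne and silyl ethers are inert at −78 °C.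

Step 11
Reactants: 14 3-butyn-1-ol
Product: 15 1-[(but-3-yn-1-yloxy)methyl]-4-methoxybenzene
Conditions: NaH, 4-MeOC6H4CH2Cl, n-Bu4NI (cat.), THF/DMF, 0 °C → rt
Reagents that add atoms: 4-methoxybenzyl chloride, COc1ccc(CCl)cc1
Why: Williamson etherification of the primary alkoxide, which forms well before the far less acidic alkyne C–H is touched.

Step 12
Reactants: 15 1-[(but-3-yn-1-yloxy)methyl]-4-methoxybenzene
Product: 17 5-(PMBO)pent-2-yn-1-ol, via lithium 4-(PMBO)but-1-yn-1-ide 16 (not isolated)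
Conditions: n-BuLi, THF, −78 °C; (CH2O)n, −78 °C → rt; H2O
Reagents that add atoms: paraformaldehyde (as formaldehyde), C=O
Why: Acetylide hydroxymethylation: deprotonation of the terminal alkyne and 1,2-addition of the lithium acetylide to formaldehyde add C7.

Step 13
Reactants: 17 5-(PMBO)pent-2-yn-1-ol
Product: 18 (2E)-5-(PMBO)pent-2-en-1-ol
Conditions: NaAlH2(OCH2CH2OMe)2, THF, 0 °C → rt; aq. potassium sodium tartrate
Reagents that add atoms: none
Why: Hydroxyl-directed trans-hydroalumination of a propargylic alcohol through a five-membered cyclic alkenylalanate, whose protonolysis should give only the (E)-allylic alcohol (C5=C6).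

Step 14
Reactants: 18 (2E)-5-(PMBO)pent-2-en-1-ol
Product: 19 1-({[(3E)-5-chloropent-3-en-1-yl]oxy}methyl)-4-methoxybenzene
Conditions: NCS, Me2S, CH2Cl2, −20 → 0 °C
Reagents that add atoms: N-chlorosuccinimide, O=C1CCC(=O)N1Cl
Why: Allylic chlorination by chlorosulfonium activation (Corey–Kim-type reagent): the alkoxysulfonium salt is displaced by chloride in a direct SN2 reaction at the primary carbon, so the (E)-alkene is neither transposed nor isomerised.

Step 15
Reactants: 13 (4S,6R,8S)-4,8-bis(TBSO)heptadec-1-yn-6-ol; 19 1-({[(3E)-5-chloropent-3-en-1-yl]oxy}methyl)-4-methoxybenzene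
Product: 21 (3E,6E,9S,11R,13S)-9,13-bis(TBSO)-1-(PMBO)-7-methyldocosa-3,6-dien-11-ol, via (E)-alkenyldimethylalane 20 (not isolated)
Conditions: Me3Al (4 equiv), Cp2ZrCl2 (1 equiv), CH2Cl2, 0 °C → rt; evaporate; then 19, Pd(PPh3)4 (5 mol %), THF, rt; aq. work-up
Reagents that add atoms: trimethylaluminium, C[Al](C)C
Why: Zirconium-catalysed methylalumination followed by Negishi alkenyl–allyl coupling: syn addition of Me–Al across the terminal alkyne (Me to C9, Al to C8) gives the (E)-2-methylalkenylalane with the C13 hydroxyl masked in situ as its aluminium alkoxide, and zerovalent palladium then joins the alkenyl group to the unsubstituted terminus of the π-allyl complex from 19 with retention of both alkene geometries (C7–C8).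

Step 16
Reactants: 21 (3E,6E,9S,11R,13S)-9,13-bis(TBSO)-1-(PMBO)-7-methyldocosa-3,6-dien-11-ol
Product: 22 (3E,6E,9S,11R,13S)-9,13-bis(TBSO)-1-(PMBO)-7-methyldocosa-3,6-dien-11-yl bromoacetate
Conditions: BrCH2CO2H, DCC, DMAP (cat.), CH2Cl2, 0 °C → rt
Reagents that add atoms: bromoacetic acid, OC(=O)CBr
Why: Steglich esterification of the only free hydroxyl (C13); carbodiimide activation avoids stoichiometric amine base that would quaternise on the α-bromo ester.

Step 17
Reactants: 22 (3E,6E,9S,11R,13S)-9,13-bis(TBSO)-1-(PMBO)-7-methyldocosa-3,6-dien-11-yl bromoacetate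
Product: 23 (3E,6E,9S,11R,13S)-9,13-bis(TBSO)-1-hydroxy-7-methyldocosa-3,6-dien-11-yl bromoacetate
Conditions: DDQ, CH2Cl2/pH 7 buffer, 0 °C
Reagents that add atoms: none
Why: Oxidative PMB ether cleavage: DDQ abstracts hydride from the electron-rich benzylic position and the oxocarbenium ion is hydrolysed, while silyl ethers, the bromoacetate and the non-conjugated alkenes should survive buffered conditions at 0 °C.

Step 18
Reactants: 23 (3E,6E,9S,11R,13S)-9,13-bis(TBSO)-1-hydroxy-7-methyldocosa-3,6-dien-11-yl bromoacetate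
Product: 24 (3E,6E,9S,11R,13S)-9,13-bis(TBSO)-7-methyl-1-oxodocosa-3,6-dien-11-yl bromoacetate
Conditions: Dess–Martin periodinane, NaHCO3, CH2Cl2, 0 °C → rt; used crude
Reagents that add atoms: none
Why: Dess–Martin oxidation under bicarbonate buffer should give the β,γ-unsaturated C3 aldehyde without acid or base strong enough to move C5=C6 into conjugation.

Step 19
Reactants: 24 (3E,6E,9S,11R,13S)-9,13-bis(TBSO)-7-methyl-1-oxodocosa-3,6-dien-11-yl bromoacetate
Product: 26 (6E,9E,12S,14R)-12-(TBSO)-14-[(2S)-2-(TBSO)undecyl]-4-hydroxy-10-methyl-1-oxacyclotetradeca-6,9-dien-2-one, via samarium ester enolate 25 (not isolated)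
Conditions: SmI2 (3 equiv), THF, −78 °C, slow addition of 24 (final ca. 0.002 M); then H2O
Reagents that add atoms: none
Why: Two single-electron transfers from divalent samarium cleave the C–Br bond of the bromoacetate and give the trivalent samarium ester enolate 25, which adds to the C3 aldehyde to form C2–C3; this is an intramolecular samarium Reformatsky reaction, the closest known type being the SmI2-promoted macrolactonisation of formyl-terminated bromoacetates. The single ring, the 14-membered lactone, closes in a 14-exo-trig aldol mode in which the oxophilic samarium bridges the enolate and aldehyde oxygens and so templates the large ring. The only new stereocentre, C3, is formed without useful control, and none is needed because it is oxidised in step 20. The step needs reduction of C–Br in preference to ketyl formation at the aldehyde and ring closure in preference to intermolecular aldol or pinacol coupling: the α-bromo ester is reduced far faster than an aliphatic aldehyde at −78 °C, and slow addition of 24 to excess SmI2 keeps the stationary concentration of aldehyde and enolate very low. The enolate is only weakly basic and the medium is neutral, so the β,γ-unsaturated aldehyde and the skipped C5=C6/C8=C9 diene should not isomerise and the silyl ethers are unaffected.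

Step 20
Reactants: 26 (6E,9E,12S,14R)-12-(TBSO)-14-[(2S)-2-(TBSO)undecyl]-4-hydroxy-10-methyl-1-oxacyclotetradeca-6,9-dien-2-one
Product: 27 (6E,9E,12S,14R)-12-(TBSO)-14-[(2S)-2-(TBSO)undecyl]-10-methyl-1-oxacyclotetradeca-6,9-diene-2,4-dione
Conditions: Dess–Martin periodinane (1.5 equiv), NaHCO3, CH2Cl2, rt
Reagents that add atoms: none
Why: Dess–Martin oxidation of the β-hydroxy lactone to the β-keto lactone, in which both C3 epimers converge on one compound.

Step 21
Reactants: 27 (6E,9E,12S,14R)-12-(TBSO)-14-[(2S)-2-(TBSO)undecyl]-10-methyl-1-oxacyclotetradeca-6,9-diene-2,4-dione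
Product: 28 (3E,6E,9E,12S,14R)-12-(TBSO)-14-[(2S)-2-(TBSO)undecyl]-10-methyl-2-oxo-1-oxacyclotetradeca-3,6,9-trien-4-yl trifluoromethanesulfonate
Conditions: Tf2O (2 equiv), 25% aq. Me4NOH (5 equiv), toluene, 5 °C, 15 min
Reagents that add atoms: trifluoromethanesulfonic anhydride, O=S(=O)(OS(=O)(=O)C(F)(F)F)C(F)(F)F
Why: Enol triflation of a β-keto ester under non-chelating Schotten–Baumann conditions: only C2–H, flanked by both carbonyls, is removed, so the alkene is fixed at C2=C3, and the ammonium enolate should adopt the dipole-minimised geometry with O3 anti to the lactone carbonyl, so that O-sulfonylation gives the (E)-enol triflate.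

Step 22
Reactants: 29 tert-butyl bromoacetate
Product: 30 bromo(2-tert-butoxy-2-oxoethyl)zinc (THF solution)
Conditions: Zn dust (activated with BrCH2CH2Br, TMSCl), THF, rt → 40 °C
Reagents that add atoms: zinc, [Zn]
Why: Oxidative insertion of activated zinc into the C–Br bond of the α-bromo ester gives the Reformatsky reagent, used directly as its solution.

Step 23
Reactants: 28 (3E,6E,9E,12S,14R)-12-(TBSO)-14-[(2S)-2-(TBSO)undecyl]-10-methyl-2-oxo-1-oxacyclotetradeca-3,6,9-trien-4-yl trifluoromethanesulfonate; 30 bromo(2-tert-butoxy-2-oxoethyl)zinc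
Product: 31 tert-butyl {(3E,6E,9E,12S,14R)-12-(TBSO)-14-[(2S)-2-(TBSO)undecyl]-10-methyl-2-oxo-1-oxacyclotetradeca-3,6,9-trien-4-yl}acetate
Conditions: Pd(PPh3)4 (10 mol %), THF, 50 °C
Reagents that add atoms: none
Why: Negishi coupling: oxidative addition of zerovalent palladium into the electron-poor C3–OTf bond, transmetalation from the zinc ester enolate and reductive elimination with retention of alkene geometry should place the CH2CO2t-Bu arm trans to C1.

Step 24
Reactants: 31 tert-butyl {(3E,6E,9E,12S,14R)-12-(TBSO)-14-[(2S)-2-(TBSO)undecyl]-10-methyl-2-oxo-1-oxacyclotetradeca-3,6,9-trien-4-yl}acetate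
Product: 32 tert-butyl {(3E,6E,9E,12S,14R)-12-hydroxy-14-[(2S)-2-hydroxyundecyl]-10-methyl-2-oxo-1-oxacyclotetradeca-3,6,9-trien-4-yl}acetate
Conditions: HF·pyridine, pyridine, THF, 0 °C → rt
Reagents that add atoms: none
Why: Fluoride-mediated desilylation under buffered acidic conditions should cleave both secondary TBS ethers while the tert-butyl ester, the lactone and the base-sensitive 3-substituted glutaconate system are untouched.

Step 25
Reactants: 32 tert-butyl {(3E,6E,9E,12S,14R)-12-hydroxy-14-[(2S)-2-hydroxyundecyl]-10-methyl-2-oxo-1-oxacyclotetradeca-3,6,9-trien-4-yl}acetate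
Product: 33 {(3E,6E,9E,12S,14R)-12-hydroxy-14-[(2S)-2-hydroxyundecyl]-10-methyl-2-oxo-1-oxacyclotetradeca-3,6,9-trien-4-yl}acetic acid (CNP0213378.2)
Conditions: TFA/CH2Cl2 (1:4), 0 °C
Reagents that add atoms: none
Why: Acidolysis of the tert-butyl ester (loss of the tert-butyl cation as isobutene) unveils the carboxylic acid without any base, so the position and (E)-geometry of C2=C3 should be kept.

**Compound list**

1 | tert-butyl (3R,5S)-6-chloro-3,5-dihydroxyhexanoate | ClC[C@@H](O)C[C@@H](O)CC(=O)OC(C)(C)C | starting material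
2 | tert-butyl (3R)-3-hydroxy-4-[(2S)-oxiran-2-yl]butanoate | C1O[C@H]1C[C@@H](O)CC(=O)OC(C)(C)C | intermediate
3 | tert-butyl (3R)-3-[(tert-butyldimethylsilyl)oxy]-4-[(2S)-oxiran-2-yl]butanoate | C1O[C@H]1C[C@@H](O[Si](C)(C)C(C)(C)C)CC(=O)OC(C)(C)C | intermediate
4 | (3R)-3-[(tert-butyldimethylsilyl)oxy]-4-[(2S)-oxiran-2-yl]butanal | C1O[C@H]1C[C@@H](O[Si](C)(C)C(C)(C)C)CC=O | intermediate
5 | tert-butyldimethyl{[(2S)-1-[(2S)-oxiran-2-yl]pent-4-yn-2-yl]oxy}silane | C1O[C@H]1C[C@@H](O[Si](C)(C)C(C)(C)C)CC#C | intermediate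
6 | decanal | CCCCCCCCCC=O | starting material
7 | 2-nonyl-1,3-dithiane | CCCCCCCCCC1SCCCS1 | intermediate
8 | 2-lithio-2-nonyl-1,3-dithiane (not isolated) | CCCCCCCCCC1([Li])SCCCS1 | intermediate
9 | (2S,4S)-4-[(tert-butyldimethylsilyl)oxy]-1-(2-nonyl-1,3-dithian-2-yl)hept-6-yn-2-ol | CCCCCCCCCC1(SCCCS1)C[C@@H](O)C[C@@H](O[Si](C)(C)C(C)(C)C)CC#C | intermediate
10 | (4S,6S)-4-[(tert-butyldimethylsilyl)oxy]-6-hydroxyheptadec-1-yn-8-one | CCCCCCCCCC(=O)C[C@@H](O)C[C@@H](O[Si](C)(C)C(C)(C)C)CC#C | intermediate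
11 | (4S,6R,8S)-4-[(tert-butyldimethylsilyl)oxy]-8-hydroxyheptadec-1-yn-6-yl benzoate | CCCCCCCCC[C@H](O)C[C@@H](OC(=O)c1ccccc1)C[C@@H](O[Si](C)(C)C(C)(C)C)CC#C | intermediate
12 | (4S,6R,8S)-4,8-bis[(tert-butyldimethylsilyl)oxy]heptadec-1-yn-6-yl benzoate | CCCCCCCCC[C@H](O[Si](C)(C)C(C)(C)C)C[C@@H](OC(=O)c1ccccc1)C[C@@H](O[Si](C)(C)C(C)(C)C)CC#C | intermediate
13 | (4S,6R,8S)-4,8-bis[(tert-butyldimethylsilyl)oxy]heptadec-1-yn-6-ol | CCCCCCCCC[C@H](O[Si](C)(C)C(C)(C)C)C[C@@H](O)C[C@@H](O[Si](C)(C)C(C)(C)C)CC#C | intermediate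
14 | 3-butyn-1-ol | C#CCCO | starting material
15 | 1-[(but-3-yn-1-yloxy)methyl]-4-methoxybenzene | C#CCCOCc1ccc(OC)cc1 | intermediate
16 | lithium 4-[(4-methoxybenzyl)oxy]but-1-yn-1-ide (not isolated) | [Li]C#CCCOCc1ccc(OC)cc1 | intermediate
17 | 5-[(4-methoxybenzyl)oxy]pent-2-yn-1-ol | OCC#CCCOCc1ccc(OC)cc1 | intermediate
18 | (2E)-5-[(4-methoxybenzyl)oxy]pent-2-en-1-ol | OC/C=C/CCOCc1ccc(OC)cc1 | intermediate
19 | 1-({[(3E)-5-chloropent-3-en-1-yl]oxy}methyl)-4-methoxybenzene | ClC/C=C/CCOCc1ccc(OC)cc1 | intermediate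
20 | {(1E,4S,6R,8S)-4,8-bis[(tert-butyldimethylsilyl)oxy]-6-[(dimethylalumanyl)oxy]-2-methylheptadec-1-en-1-yl}dimethylalumane (not isolated) | CCCCCCCCC[C@H](O[Si](C)(C)C(C)(C)C)C[C@@H](O[Al](C)C)C[C@@H](O[Si](C)(C)C(C)(C)C)C/C(C)=C/[Al](C)C | intermediate
21 | (3E,6E,9S,11R,13S)-9,13-bis[(tert-butyldimethylsilyl)oxy]-1-[(4-methoxybenzyl)oxy]-7-methyldocosa-3,6-dien-11-ol | CCCCCCCCC[C@H](O[Si](C)(C)C(C)(C)C)C[C@@H](O)C[C@@H](O[Si](C)(C)C(C)(C)C)C/C(C)=C/C/C=C/CCOCc1ccc(OC)cc1 | intermediate
22 | (3E,6E,9S,11R,13S)-9,13-bis[(tert-butyldimethylsilyl)oxy]-1-[(4-methoxybenzyl)oxy]-7-methyldocosa-3,6-dien-11-yl bromoacetate | CCCCCCCCC[C@H](O[Si](C)(C)C(C)(C)C)C[C@@H](OC(=O)CBr)C[C@@H](O[Si](C)(C)C(C)(C)C)C/C(C)=C/C/C=C/CCOCc1ccc(OC)cc1 | intermediate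
23 | (3E,6E,9S,11R,13S)-9,13-bis[(tert-butyldimethylsilyl)oxy]-1-hydroxy-7-methyldocosa-3,6-dien-11-yl bromoacetate | CCCCCCCCC[C@H](O[Si](C)(C)C(C)(C)C)C[C@@H](OC(=O)CBr)C[C@@H](O[Si](C)(C)C(C)(C)C)C/C(C)=C/C/C=C/CCO | intermediate
24 | (3E,6E,9S,11R,13S)-9,13-bis[(tert-butyldimethylsilyl)oxy]-7-methyl-1-oxodocosa-3,6-dien-11-yl bromoacetate | CCCCCCCCC[C@H](O[Si](C)(C)C(C)(C)C)C[C@@H](OC(=O)CBr)C[C@@H](O[Si](C)(C)C(C)(C)C)C/C(C)=C/C/C=C/CC=O | intermediate
25 | diiodosamarium 1-{[(3E,6E,9S,11R,13S)-9,13-bis[(tert-butyldimethylsilyl)oxy]-7-methyl-1-oxodocosa-3,6-dien-11-yl]oxy}ethen-1-olate (not isolated) | CCCCCCCCC[C@H](O[Si](C)(C)C(C)(C)C)C[C@@H](OC(=C)O[Sm](I)I)C[C@@H](O[Si](C)(C)C(C)(C)C)C/C(C)=C/C/C=C/CC=O | intermediate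
26 | (6E,9E,12S,14R)-12-[(tert-butyldimethylsilyl)oxy]-14-[(2S)-2-[(tert-butyldimethylsilyl)oxy]undecyl]-4-hydroxy-10-methyl-1-oxacyclotetradeca-6,9-dien-2-one (C4 epimers) | CCCCCCCCC[C@H](O[Si](C)(C)C(C)(C)C)C[C@@H]1C[C@@H](O[Si](C)(C)C(C)(C)C)C/C(C)=C/C/C=C/CC(O)CC(=O)O1 | intermediate
27 | (6E,9E,12S,14R)-12-[(tert-butyldimethylsilyl)oxy]-14-[(2S)-2-[(tert-butyldimethylsilyl)oxy]undecyl]-10-methyl-1-oxacyclotetradeca-6,9-diene-2,4-dione | CCCCCCCCC[C@H](O[Si](C)(C)C(C)(C)C)C[C@@H]1C[C@@H](O[Si](C)(C)C(C)(C)C)C/C(C)=C/C/C=C/CC(=O)CC(=O)O1 | intermediate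
28 | (3E,6E,9E,12S,14R)-12-[(tert-butyldimethylsilyl)oxy]-14-[(2S)-2-[(tert-butyldimethylsilyl)oxy]undecyl]-10-methyl-2-oxo-1-oxacyclotetradeca-3,6,9-trien-4-yl trifluoromethanesulfonate | CCCCCCCCC[C@H](O[Si](C)(C)C(C)(C)C)C[C@@H]1C[C@@H](O[Si](C)(C)C(C)(C)C)C/C(C)=C/C/C=C/C/C(OS(=O)(=O)C(F)(F)F)=C\C(=O)O1 | intermediate
29 | tert-butyl bromoacetate | BrCC(=O)OC(C)(C)C | starting material
30 | bromo(2-tert-butoxy-2-oxoethyl)zinc | Br[Zn]CC(=O)OC(C)(C)C | intermediate
31 | tert-butyl {(3E,6E,9E,12S,14R)-12-[(tert-butyldimethylsilyl)oxy]-14-[(2S)-2-[(tert-butyldimethylsilyl)oxy]undecyl]-10-methyl-2-oxo-1-oxacyclotetradeca-3,6,9-trien-4-yl}acetate | CCCCCCCCC[C@H](O[Si](C)(C)C(C)(C)C)C[C@@H]1C[C@@H](O[Si](C)(C)C(C)(C)C)C/C(C)=C/C/C=C/C/C(CC(=O)OC(C)(C)C)=C\C(=O)O1 | intermediate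
32 | tert-butyl {(3E,6E,9E,12S,14R)-12-hydroxy-14-[(2S)-2-hydroxyundecyl]-10-methyl-2-oxo-1-oxacyclotetradeca-3,6,9-trien-4-yl}acetate | CCCCCCCCC[C@H](O)C[C@@H]1C[C@@H](O)C/C(C)=C/C/C=C/C/C(CC(=O)OC(C)(C)C)=C\C(=O)O1 | intermediate
33 | {(3E,6E,9E,12S,14R)-12-hydroxy-14-[(2S)-2-hydroxyundecyl]-10-methyl-2-oxo-1-oxacyclotetradeca-3,6,9-trien-4-yl}acetic acid | CCCCCCCCC[C@H](O)C[C@@H]1C[C@@H](O)C/C(C)=C/C/C=C/C/C(CC(=O)O)=C\C(=O)O1 | target

**Step count**

Total: 25 steps. Longest linear sequence: 19 steps from 1 (steps 1–4, 6–10, 15–21, 23–25).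

**Steps most likely to fail**

Step 19 (samarium Reformatsky macrocyclisation). What may go wrong: ketyl formation and pinacol coupling at the aldehyde, protonation of the enolate before it finds the aldehyde (leaving a C13 acetate), intermolecular aldol oligomerisation, or migration of C5=C6 into conjugation with the aldehyde before closure. The fallback closes the ring at O–C1 instead; it sets out from 21 and comes back at 27. DDQ in CH2Cl2/pH 7 buffer should remove the PMB group to give (3E,6E,9S,11R,13S)-9,13-bis[(tert-butyldimethylsilyl)oxy]-7-methyldocosa-3,6-diene-1,11-diol F1. TEMPO with PhI(OAc)2 should oxidise only the primary alcohol, giving (3E,6E,9S,11R,13S)-9,13-bis[(tert-butyldimethylsilyl)oxy]-11-hydroxy-7-methyldocosa-3,6-dienal F2. Roskamp homologation with tert-butyl diazoacetate and catalytic SnCl2 should turn the aldehyde into the β-keto ester tert-butyl (5E,8E,11S,13R,15S)-11,15-bis[(tert-butyldimethylsilyl)oxy]-13-hydroxy-9-methyl-3-oxotetracosa-5,8-dienoate F3. Heating F3 in toluene at high dilution should expel tert-butanol, and the acylketene should be trapped by the C13 hydroxyl to give 27 directly.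

Step 21 ((E)-selective enol triflation). What may go wrong: loss of geometric control when part of the enolate reacts through a chelated form, attack of hydroxide on the lactone or on the product triflate, and deprotonation at C4 with drift of C5=C6 into conjugation. The fallback sets out from 27 and comes back at 31. Sulfonylation with TsCl, N-methylimidazole and Et3N in MeCN (amine-only, lithium-free conditions that favour the E isomer) should give (3E,6E,9E,12S,14R)-12-[(tert-butyldimethylsilyl)oxy]-14-[(2S)-2-[(tert-butyldimethylsilyl)oxy]undecyl]-10-methyl-2-oxo-1-oxacyclotetradeca-3,6,9-trien-4-yl 4-methylbenzenesulfonate F4. This enol tosylate is configurationally stable and can be purified by chromatography to remove any Z isomer. Negishi coupling of F4 with 30 under Pd(OAc)2/SPhos catalysis should then give 31.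

Step 23 (Negishi coupling with the zinc ester enolate). What may go wrong: slow transmetalation of the zinc enolate, which would allow reduction of the triflate, or migration and E/Z scrambling of C2=C3 through the glutaconate dienolate. The fallback reverses the polarity of the partners; it sets out from 28 and comes back at 31. Miyaura borylation (B2pin2, PdCl2(PPh3)2, PPh3, KOPh, toluene, 50 °C) should give, with retention, (3Z,6E,9E,12S,14R)-12-[(tert-butyldimethylsilyl)oxy]-14-[(2S)-2-[(tert-butyldimethylsilyl)oxy]undecyl]-10-methyl-4-(4,4,5,5-tetramethyl-1,3,2-dioxaborolan-2-yl)-1-oxacyclotetradeca-3,6,9-trien-2-one F5. Suzuki–Miyaura coupling of F5 with tert-butyl bromoacetate 29 (Pd(OAc)2, P(o-tol)3, K3PO4, THF/H2O, rt) should then give 31.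

**Further compounds**

F1 | step 19 | (3E,6E,9S,11R,13S)-9,13-bis[(tert-butyldimethylsilyl)oxy]-7-methyldocosa-3,6-diene-1,11-diol | CCCCCCCCC[C@H](O[Si](C)(C)C(C)(C)C)C[C@@H](O)C[C@@H](O[Si](C)(C)C(C)(C)C)C/C(C)=C/C/C=C/CCO
F2 | step 19 | (3E,6E,9S,11R,13S)-9,13-bis[(tert-butyldimethylsilyl)oxy]-11-hydroxy-7-methyldocosa-3,6-dienal | CCCCCCCCC[C@H](O[Si](C)(C)C(C)(C)C)C[C@@H](O)C[C@@H](O[Si](C)(C)C(C)(C)C)C/C(C)=C/C/C=C/CC=O
F3 | step 19 | tert-butyl (5E,8E,11S,13R,15S)-11,15-bis[(tert-butyldimethylsilyl)oxy]-13-hydroxy-9-methyl-3-oxotetracosa-5,8-dienoate | CCCCCCCCC[C@H](O[Si](C)(C)C(C)(C)C)C[C@@H](O)C[C@@H](O[Si](C)(C)C(C)(C)C)C/C(C)=C/C/C=C/CC(=O)CC(=O)OC(C)(C)C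
F4 | step 21 | (3E,6E,9E,12S,14R)-12-[(tert-butyldimethylsilyl)oxy]-14-[(2S)-2-[(tert-butyldimethylsilyl)oxy]undecyl]-10-methyl-2-oxo-1-oxacyclotetradeca-3,6,9-trien-4-yl 4-methylbenzenesulfonate | CCCCCCCCC[C@H](O[Si](C)(C)C(C)(C)C)C[C@@H]1C[C@@H](O[Si](C)(C)C(C)(C)C)C/C(C)=C/C/C=C/C/C(OS(=O)(=O)c2ccc(C)cc2)=C\C(=O)O1
F5 | step 23 | (3Z,6E,9E,12S,14R)-12-[(tert-butyldimethylsilyl)oxy]-14-[(2S)-2-[(tert-butyldimethylsilyl)oxy]undecyl]-10-methyl-4-(4,4,5,5-tetramethyl-1,3,2-dioxaborolan-2-yl)-1-oxacyclotetradeca-3,6,9-trien-2-one | CCCCCCCCC[C@H](O[Si](C)(C)C(C)(C)C)C[C@@H]1C[C@@H](O[Si](C)(C)C(C)(C)C)C/C(C)=C/C/C=C/C/C(B2OC(C)(C)C(C)(C)O2)=C\C(=O)O1
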